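**Retrosynthetic overview**

1. Labels: rings A/C/B are the catechol-bearing flavanone (unprimed atoms, ring B on C2); rings D/F/E are the naringenin half (doubly primed atoms). The strategy rests on C3 of ring C: it carries the fully substituted ring D carbon C8'' and lies between the C4 carbonyl and the O1-bearing C2, which is an α-aryl-β-oxy enone once ring C is drawn as a chromone.
2. Endgame: the seven benzyl ethers come off last (H2, Pd/C). Before that, C2 and C3 are set together (cis, 2R,3R) by asymmetric 1,4-reduction of a 2,3-diarylchromone, and the ring F carbinol that this reduction also makes is re-oxidised.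
3. Key disconnection, O1–C2 and C3–C8'' in one step: the arylpalladium species from (S)-8''-iodo-tri-O-benzylnaringenin activates an aryl ynone, an ortho benzyloxy oxygen of ring A closes ring C (6-endo) with loss of its benzyl group, and reductive elimination joins C3 to C8''.
4. Ynone: 2,4,6-trihydroxybenzaldehyde is benzylated three times with benzyl bromide, the aldehyde takes up lithiated 3,4-bis(benzyloxy)phenylacetylene, then MnO2. Iodide: (S)-naringenin (source of rings D, E, F and of C2''), Mitsunobu benzylation, C8'' iodination.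
5. Ring order: rings A, B, D, E and F are bought; ring C is the only ring made (step 7).

Key step: step 7

Remarks on the chemistry:
- (S)-Naringenin of high enantiomeric purity is assumed as the commercial material; the enantiomeric purity would be checked at compound 10.
- (R)-DTBM-SEGPHOS is written for hydride delivery to the face of C2 from which O1, C1' and C3 appear counterclockwise (this gives 2R). If a model 2,3-diarylchromone showed the opposite sense, the antipodal ligand would be used.
- Chromone 12 may exist as rotamers about the hindered C3–C8'' bond; they would be carried on together, since this bond is not a stereogenic element of the target.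

**Route**

Step 1
Reactants: 1 2,4,6-trihydroxybenzaldehyde; 2 benzyl bromide (three equivalents are incorporated)
Product: 3 2,4,6-tris(benzyloxy)benzaldehyde
Conditions: BnBr (3.6 equiv), K2CO3 (4.5 equiv), DMF, 60 °C
Reagents that add atoms: benzyl bromide, BrCc1ccccc1
Why: Williamson ether synthesis run at all three phenols, so that three equivalents of 2 end up in the product; the formyl group lowers the nucleophilicity of the ring carbons so that O-benzylation should prevail over C-benzylation, and excess bromide with heat should also alkylate the two chelated ortho phenols.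

Step 2
Reactants: 4 3,4-bis(benzyloxy)benzaldehyde
Product: 5 1,2-bis(benzyloxy)-4-ethynylbenzene
Conditions: dimethyl (1-diazo-2-oxopropyl)phosphonate (1.3 equiv), K2CO3 (2 equiv), MeOH–THF, 0 °C to rt
Reagents that add atoms: dimethyl (1-diazo-2-oxopropyl)phosphonate, CC(=O)C(=[N+]=[N-])P(=O)(OC)OC
Why: Seyferth–Gilbert homologation with the Ohira–Bestmann reagent turns a non-enolisable aryl aldehyde into the terminal alkyne under conditions that benzyl ethers tolerate.

Step 3
Reactants: 5 1,2-bis(benzyloxy)-4-ethynylbenzene; 3 2,4,6-tris(benzyloxy)benzaldehyde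
Product: 7 rac-1-[2,4,6-tris(benzyloxy)phenyl]-3-[3,4-bis(benzyloxy)phenyl]prop-2-yn-1-ol, via lithium acetylide 6 (not isolated)
Conditions: n-BuLi (1.15 equiv), THF, −78 °C; then 3, −78 to 0 °C; H2O
Reagents that add atoms: none
Why: 1,2-addition of a lithium acetylide to a non-enolisable aldehyde; the carbinol centre is formed racemic and is removed in step 4.

Step 4
Reactants: 7 rac-1-[2,4,6-tris(benzyloxy)phenyl]-3-[3,4-bis(benzyloxy)phenyl]prop-2-yn-1-ol
Product: 8 1-[2,4,6-tris(benzyloxy)phenyl]-3-[3,4-bis(benzyloxy)phenyl]prop-2-yn-1-one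
Conditions: activated MnO2 (15 equiv), CH2Cl2, rt
Reagents that add atoms: none
Why: MnO2 oxidation of a benzylic and propargylic alcohol to the ynone; the neutral conditions should spare the acid-sensitive carbinol and the benzyl ethers.

Step 5
Reactants: 9 (S)-naringenin
Product: 10 (2S)-5,7-bis(benzyloxy)-2-[4-(benzyloxy)phenyl]chroman-4-one
Conditions: BnOH, PPh3, DIAD (4.5 equiv each), THF, 0 to 40 °C
Reagents that add atoms: benzyl alcohol, OCc1ccccc1
Why: Mitsunobu etherification of the 7-OH, the ring E OH and then the chelated 5-OH avoids carbonate bases, which open ring F by retro-oxa-Michael reaction and would racemise C2''; C2'' is not touched, so S should be retained.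

Step 6
Reactants: 10 (2S)-5,7-bis(benzyloxy)-2-[4-(benzyloxy)phenyl]chroman-4-one
Product: 11 (2S)-5,7-bis(benzyloxy)-2-[4-(benzyloxy)phenyl]-8-iodochroman-4-one
Conditions: NIS (1.05 equiv), TFA (0.1 equiv), MeCN–CH2Cl2, 0 °C, dark
Reagents that add atoms: N-iodosuccinimide, O=C1CCC(=O)N1I
Why: electrophilic aromatic iodination; ring D with three oxygen donors is far more reactive than ring E, and C8'' (between O1'' and the 7''-benzyloxy group, para to the 5''-benzyloxy group) is less hindered than C6'' (between two benzyloxy groups), as in the 8-halogenation of 5,7-dialkoxyflavonoids.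

Step 7
Reactants: 8 1-[2,4,6-tris(benzyloxy)phenyl]-3-[3,4-bis(benzyloxy)phenyl]prop-2-yn-1-one (1.3 equiv); 11 (2S)-5,7-bis(benzyloxy)-2-[4-(benzyloxy)phenyl]-8-iodochroman-4-one
Product: 12 5,7-bis(benzyloxy)-2-[3,4-bis(benzyloxy)phenyl]-3-[(2S)-5,7-bis(benzyloxy)-2-(4-benzyloxyphenyl)-4-oxochroman-8-yl]-4H-chromen-4-one (heptabenzyl ether)
Conditions: Pd2(dba)3 (5 mol %), tri(2-furyl)phosphine (20 mol %), KOAc (3 equiv), dry DMF, 80 °C
Reagents that add atoms: none
Why: Proposed new method: oxidative addition of 11 to zerovalent palladium gives an arylpalladium iodide which, after iodide–acetate exchange, binds the ynone of 8 as a π-acid; an ortho benzyloxy oxygen of ring A attacks C2 anti to palladium, the O-benzyl oxonium so formed is debenzylated by acetate, and the chromon-3-yl(aryl)palladium eliminates reductively to form C3–C8''. The closest known reaction types are the palladium-catalysed cyclisation–arylation of 2-alkynylphenols and of tert-butyl 2-alkynylbenzaldimines with aryl halides (the second also sheds an alkyl group from the nucleophile) and the ICl-induced dealkylative cyclisation of 2-alkoxyaryl ynones to 3-iodochromones; an arylpalladium electrophile has not been shown on such ynones. Ring C closes through O1–C2 in the 6-endo-dig mode, preferred over 5-exo because the carbonyl polarises the alkyne and the electron-rich ring B stabilises positive charge at C2, so that palladium ends on C3. No stereocentre is formed: C2'' of 11 is not involved, and hindered rotation about C3–C8'' can at most give rotamers. The step needs aryl transfer to beat proton-terminated closure and syn carbopalladation; the nucleophile is therefore an ether, which brings no proton and does not add to the ynone under base as a free 2-hydroxyaryl ynone would, so ring closure can start only on the palladium-bound alkyne, and the two ortho benzyloxy groups are equivalent, so either one gives 12. Acetate in place of carbonate traps the benzyl group as benzyl acetate before it can shift to C3 and is too weak a base to open ring F.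

Step 8
Reactants: 12 heptabenzyl chromone–flavanone
Product: 13 (2R,3R)-5,7-bis(benzyloxy)-2-[3,4-bis(benzyloxy)phenyl]-3-[(2S)-5,7-bis(benzyloxy)-2-(4-benzyloxyphenyl)-4-hydroxychroman-8-yl]chroman-4-one (2,3-cis; mixture of epimers at the carbinol carbon C4'')
Conditions: Cu(OAc)2 (10 mol %), (R)-DTBM-SEGPHOS (11 mol %), (EtO)2MeSiH (5 equiv), t-BuOH (5 equiv), toluene, 0 °C to rt; then aq. NH4F
Reagents that add atoms: none
Why: Proposed new method: the bisphosphine-bound CuH should add hydride to C2 of the chromone on the face chosen by the ligand (2R), t-BuOH then protonates the copper enolate at C3 anti to the pseudo-axial C2 aryl group so that H2 and H3 end up cis (3R), and the ring F aryl ketone is reduced to its carbinol by the same catalyst in the same flask; the closest known reactions are the CuH-catalysed asymmetric 1,4-reductions of 2-substituted chromones and of β,β-disubstituted cyclic enones, which have not been shown on a tetrasubstituted 2,3-diarylchromone.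

Step 9
Reactants: 13 cis-chromanone with ring F carbinol
Product: 14 (2R,3R)-5,7-bis(benzyloxy)-2-[3,4-bis(benzyloxy)phenyl]-3-[(2S)-5,7-bis(benzyloxy)-2-(4-benzyloxyphenyl)-4-oxochroman-8-yl]chroman-4-one (heptabenzyl ether of the target)
Conditions: Dess–Martin periodinane (1.5 equiv), pyridine (3 equiv), CH2Cl2, 0 °C
Reagents that add atoms: none
Why: Dess–Martin oxidation of the benzylic ring F carbinol restores the C4'' ketone from both epimers, and the cold, pyridine-buffered conditions should leave the epimerisable cis C3–H untouched.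

Step 10
Reactants: 14 heptabenzyl ether of the target
Product: 15 (2R,3R)-2-(3,4-dihydroxyphenyl)-5,7-dihydroxy-3-[(2S)-5,7-dihydroxy-2-(4-hydroxyphenyl)-4-oxochroman-8-yl]chroman-4-one (CNP0105436.1)
Conditions: H2 (1 atm), 10% Pd/C, EtOAc–MeOH, rt
Reagents that add atoms: none
Why: hydrogenolysis of seven aryl benzyl ethers under neutral conditions; with no acid or base present, C3 (α to the ketone) and C2'' should not epimerise, and the ortho-oxygenated aryl ketones resist reduction.

**Compound list**

1 | 2,4,6-trihydroxybenzaldehyde | O=Cc1c(O)cc(O)cc1O | starting material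
2 | benzyl bromide | BrCc1ccccc1 | starting material
3 | 2,4,6-tris(benzyloxy)benzaldehyde | O=Cc1c(OCc2ccccc2)cc(OCc2ccccc2)cc1OCc1ccccc1 | intermediate
4 | 3,4-bis(benzyloxy)benzaldehyde | O=Cc1ccc(OCc2ccccc2)c(OCc2ccccc2)c1 | starting material
5 | 1,2-bis(benzyloxy)-4-ethynylbenzene | C#Cc1ccc(OCc2ccccc2)c(OCc2ccccc2)c1 | intermediate
6 | lithium [3,4-bis(benzyloxy)phenyl]acetylide (not isolated) | [Li]C#Cc1ccc(OCc2ccccc2)c(OCc2ccccc2)c1 | intermediate
7 | rac-1-[2,4,6-tris(benzyloxy)phenyl]-3-[3,4-bis(benzyloxy)phenyl]prop-2-yn-1-ol | OC(C#Cc1ccc(OCc2ccccc2)c(OCc2ccccc2)c1)c1c(OCc2ccccc2)cc(OCc2ccccc2)cc1OCc1ccccc1 | intermediate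
8 | 1-[2,4,6-tris(benzyloxy)phenyl]-3-[3,4-bis(benzyloxy)phenyl]prop-2-yn-1-one | O=C(C#Cc1ccc(OCc2ccccc2)c(OCc2ccccc2)c1)c1c(OCc2ccccc2)cc(OCc2ccccc2)cc1OCc1ccccc1 | intermediate
9 | (S)-naringenin | O=C1C[C@@H](c2ccc(O)cc2)Oc2cc(O)cc(O)c12 | starting material
10 | (2S)-5,7-bis(benzyloxy)-2-[4-(benzyloxy)phenyl]chroman-4-one | O=C1C[C@@H](c2ccc(OCc3ccccc3)cc2)Oc2cc(OCc3ccccc3)cc(OCc3ccccc3)c12 | intermediate
11 | (2S)-5,7-bis(benzyloxy)-2-[4-(benzyloxy)phenyl]-8-iodochroman-4-one | O=C1C[C@@H](c2ccc(OCc3ccccc3)cc2)Oc2c1c(OCc1ccccc1)cc(OCc1ccccc1)c2I | intermediate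
12 | 5,7-bis(benzyloxy)-2-[3,4-bis(benzyloxy)phenyl]-3-[(2S)-5,7-bis(benzyloxy)-2-(4-benzyloxyphenyl)-4-oxochroman-8-yl]-4H-chromen-4-one | O=C1C[C@@H](c2ccc(OCc3ccccc3)cc2)Oc2c1c(OCc1ccccc1)cc(OCc1ccccc1)c2-c1c(-c2ccc(OCc3ccccc3)c(OCc3ccccc3)c2)oc2cc(OCc3ccccc3)cc(OCc3ccccc3)c2c1=O | intermediate
13 | (2R,3R)-5,7-bis(benzyloxy)-2-[3,4-bis(benzyloxy)phenyl]-3-[(2S)-5,7-bis(benzyloxy)-2-(4-benzyloxyphenyl)-4-hydroxychroman-8-yl]chroman-4-one, epimer mixture at C4'' | OC1C[C@@H](c2ccc(OCc3ccccc3)cc2)Oc2c1c(OCc1ccccc1)cc(OCc1ccccc1)c2[C@H]1C(=O)c2c(OCc3ccccc3)cc(OCc3ccccc3)cc2O[C@H]1c1ccc(OCc2ccccc2)c(OCc2ccccc2)c1 | intermediate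
14 | (2R,3R)-5,7-bis(benzyloxy)-2-[3,4-bis(benzyloxy)phenyl]-3-[(2S)-5,7-bis(benzyloxy)-2-(4-benzyloxyphenyl)-4-oxochroman-8-yl]chroman-4-one | O=C1C[C@@H](c2ccc(OCc3ccccc3)cc2)Oc2c1c(OCc1ccccc1)cc(OCc1ccccc1)c2[C@H]1C(=O)c2c(OCc3ccccc3)cc(OCc3ccccc3)cc2O[C@H]1c1ccc(OCc2ccccc2)c(OCc2ccccc2)c1 | intermediate
15 | (2R,3R)-2-(3,4-dihydroxyphenyl)-5,7-dihydroxy-3-[(2S)-5,7-dihydroxy-2-(4-hydroxyphenyl)-4-oxochroman-8-yl]chroman-4-one | O=C1C[C@@H](c2ccc(O)cc2)Oc2c1c(O)cc(O)c2[C@H]1C(=O)c2c(O)cc(O)cc2O[C@H]1c1ccc(O)c(O)c1 | target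

**Step count**

Total: 10 steps. Longest linear sequence: 7 steps (step 1 or 2, then 3, 4, 7, 8, 9, 10).

**Steps most likely to fail**

Step 7. The arylpalladium intermediate may insert the alkyne syn (carbopalladation) or be reduced before the weakly nucleophilic ether oxygen attacks, or the benzyl group may shift from oxygen to C3 instead of leaving. The fallback uses known chemistry, sets out from 8 and 11 and comes back at 12, making the two bonds in separate steps. ICl (CH2Cl2, −78 °C) would cyclise 8 by the established dealkylative 6-endo iodocyclisation of 2-alkoxyaryl ynones to 5,7-bis(benzyloxy)-2-[3,4-bis(benzyloxy)phenyl]-3-iodochromone F1. Miyaura borylation of 11 (bis(pinacolato)diboron, PdCl2(dppf), KOAc, dioxane, 80 °C) would give the 8''-pinacolboronate of tri-O-benzylnaringenin F2. Suzuki–Miyaura coupling of F1 with F2 (Pd(OAc)2, SPhos, CsF, dioxane, 80 °C) would then form C3–C8'' and give 12.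

Step 8. Hydride transfer to the tetrasubstituted C2, flanked by two aryl groups, may be too slow or poorly face-selective (the rotamers about C3–C8'' may respond differently to the chiral catalyst), or C3 may be protonated or later epimerised into the trans series. The fallback uses known chemistry, sets out from 12 and comes back at 15. Heterogeneous hydrogenation (H2, 4 bar, Pd(OH)2/C, THF–MeOH) would add hydrogen syn across C2=C3, as in the hydrogenation of chromones and isoflavones to chromanones, which gives the cis relationship without an enolate, and would remove the seven benzyl groups in the same operation. Because C2'' is fixed, the two cis products are diastereomers: 15 and its (2S,3S,2''S) diastereomer F3, to be separated by preparative reversed-phase HPLC.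

Step 6. Iodination may go to C6'' instead of C8'', or twice, and the regioisomers may be hard to separate. The fallback fixes the iodine position before ring F exists; it sets out from benzyl bromide 2 and comes back at 11. Commercial 2,4,6-trihydroxyacetophenone would be dibenzylated (2, K2CO3, acetone; one chelated ortho hydroxyl stays free) to 1-[2-hydroxy-4,6-bis(benzyloxy)phenyl]ethanone F4. Iodination with NIS ortho to the free phenol would give 1-[2-hydroxy-3-iodo-4,6-bis(benzyloxy)phenyl]ethanone F5, with the iodine next to the oxygen that becomes O1''. Claisen–Schmidt condensation with commercial 4-(benzyloxy)benzaldehyde (KOH, EtOH) would give the chalcone F6, and oxa-Michael ring closure (NaOAc, EtOH, reflux) racemic 8-iodo-tri-O-benzylnaringenin F7. Preparative chiral HPLC would then deliver 11.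

**Further compounds**

F1 | step 7 | 5,7-bis(benzyloxy)-2-[3,4-bis(benzyloxy)phenyl]-3-iodo-4H-chromen-4-one | O=c1c(I)c(-c2ccc(OCc3ccccc3)c(OCc3ccccc3)c2)oc2cc(OCc3ccccc3)cc(OCc3ccccc3)c12
F2 | step 7 | (2S)-5,7-bis(benzyloxy)-2-[4-(benzyloxy)phenyl]-8-(4,4,5,5-tetramethyl-1,3,2-dioxaborolan-2-yl)chroman-4-one | O=C1C[C@@H](c2ccc(OCc3ccccc3)cc2)Oc2c1c(OCc1ccccc1)cc(OCc1ccccc1)c2B1OC(C)(C)C(C)(C)O1
F3 | step 8 | (2S,3S)-2-(3,4-dihydroxyphenyl)-5,7-dihydroxy-3-[(2S)-5,7-dihydroxy-2-(4-hydroxyphenyl)-4-oxochroman-8-yl]chroman-4-one | O=C1C[C@@H](c2ccc(O)cc2)Oc2c1c(O)cc(O)c2[C@@H]1C(=O)c2c(O)cc(O)cc2O[C@@H]1c1ccc(O)c(O)c1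
F4 | step 6 | 1-[2-hydroxy-4,6-bis(benzyloxy)phenyl]ethanone | CC(=O)c1c(O)cc(OCc2ccccc2)cc1OCc1ccccc1
F5 | step 6 | 1-[2-hydroxy-3-iodo-4,6-bis(benzyloxy)phenyl]ethanone | CC(=O)c1c(O)c(I)c(OCc2ccccc2)cc1OCc1ccccc1
F6 | step 6 | (E)-1-[2-hydroxy-3-iodo-4,6-bis(benzyloxy)phenyl]-3-[4-(benzyloxy)phenyl]prop-2-en-1-one | O=C(/C=C/c1ccc(OCc2ccccc2)cc1)c1c(O)c(I)c(OCc2ccccc2)cc1OCc1ccccc1
F7 | step 6 | rac-5,7-bis(benzyloxy)-2-[4-(benzyloxy)phenyl]-8-iodochroman-4-one | O=C1CC(c2ccc(OCc3ccccc3)cc2)Oc2c1c(OCc1ccccc1)cc(OCc1ccccc1)c2I
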